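**Strategy**

The route rests on disconnecting the O1–C8a bond of ring C. Because O5 and O8 of ring A are para to each other, ring A can be carried as a 1,4-benzoquinone in which C8a is the β-carbon of both the C5 quinone carbonyl and the C4 ketone. Releasing a formyl group on the carbon that becomes C3 lets its enol oxygen add to C8a, which closes the pyranone and returns ring A as the 5,8-hydroquinone in one operation. The precursor is a 2-acyl-5-isopropoxy-1,4-benzoquinone whose acyl chain carries the ring B aryl group and a dimethyl acetal. O8 methylation and a Claisen rearrangement to C6 complete the target.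

Key step: step 7

Remark: isoflavone numbering (O1, C2 to C8a, ring B primed) is used for all intermediates. Compounds 10, 11 and 12 carry one stereocentre (the carbon between ketone and acetal) and are racemic; it becomes sp2 C3 in step 7, and the target has no stereocentre.

**Route**

Step 1
Reactants: 1 resorcinol; 2 2,4,5-trimethoxyphenylacetic acid
Product: 3 1-(2,4-dihydroxyphenyl)-2-(2,4,5-trimethoxyphenyl)ethan-1-one
Conditions: BF3·OEt2 (neat), 85 °C; then aq. NaOAc
Reagents that add atoms: none
Why: BF3-mediated Friedel–Crafts C-acylation of resorcinol by the arylacetic acid should occur at C4, ortho and para to the two hydroxyls, which is the standard entry to 2,4-dihydroxydeoxybenzoins.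

Step 2
Reactants: 3 1-(2,4-dihydroxyphenyl)-2-(2,4,5-trimethoxyphenyl)ethan-1-one
Product: 4 1-(2-hydroxy-4-isopropoxyphenyl)-2-(2,4,5-trimethoxyphenyl)ethan-1-one
Conditions: 2-bromopropane (1.2 equiv), K2CO3, DMF, 50 °C
Reagents that add atoms: 2-bromopropane, CC(C)Br
Why: Williamson etherification should select the 4-OH, because the 2-OH is hydrogen-bonded to the ketone and is much less acidic and nucleophilic.

Step 3
Reactants: 4 1-(2-hydroxy-4-isopropoxyphenyl)-2-(2,4,5-trimethoxyphenyl)ethan-1-one
Product: 6 1-(2,5-dihydroxy-4-isopropoxyphenyl)-2-(2,4,5-trimethoxyphenyl)ethan-1-one, via aryl sulfate 5 (not isolated)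
Conditions: K2S2O8, aq. KOH, pyridine, 15–20 °C; then HCl to pH 1, 90 °C
Reagents that add atoms: potassium peroxydisulfate, [K+].[K+].[O-]S(=O)(=O)OOS(=O)(=O)[O-]
Why: In the Elbs persulfate oxidation the phenoxide of the 2-OH attacks peroxydisulfate through its para carbon (C5 of the aryl ketone), and acid hydrolysis of the aryl sulfate should give the para-diol.

Step 4
Reactants: 6 1-(2,5-dihydroxy-4-isopropoxyphenyl)-2-(2,4,5-trimethoxyphenyl)ethan-1-one
Product: 7 1-[2,5-bis(benzyloxy)-4-isopropoxyphenyl]-2-(2,4,5-trimethoxyphenyl)ethan-1-one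
Conditions: BnBr (2.5 equiv), K2CO3, KI (cat.), acetone, reflux, Ar
Reagents that add atoms: benzyl bromide, BrCc1ccccc1
Why: Williamson benzylation under carbonate in refluxing acetone should etherify both phenols, including the chelated one, while being too weakly basic to alkylate the benzylic methylene.

Step 5
Reactants: 7 1-[2,5-bis(benzyloxy)-4-isopropoxyphenyl]-2-(2,4,5-trimethoxyphenyl)ethan-1-one; 8 trimethyl orthoformate
Product: 10 rac-1-[2,5-bis(benzyloxy)-4-isopropoxyphenyl]-3,3-dimethoxy-2-(2,4,5-trimethoxyphenyl)propan-1-one, via silyl enol ether 9 (not isolated)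
Conditions: Me3SiOSO2CF3 (1.4 equiv), iPr2NEt (1.2 equiv), CH2Cl2, 0 °C; then 8, −20 → 0 °C; NaHCO3 quench
Reagents that add atoms: none
Why: One-pot enol silane formation followed by Mukaiyama-type addition of the silyl enol ether to the dimethoxycarbenium ion from the orthoformate should give the β-keto dimethyl acetal directly, the new α-stereocentre being formed as a racemate that step 7 erases.

Step 6
Reactants: 10 rac-1-[2,5-bis(benzyloxy)-4-isopropoxyphenyl]-3,3-dimethoxy-2-(2,4,5-trimethoxyphenyl)propan-1-one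
Product: 12 rac-2-[3,3-dimethoxy-2-(2,4,5-trimethoxyphenyl)propanoyl]-5-isopropoxy-1,4-benzoquinone, via hydroquinone acetal 11 (not isolated)
Conditions: H2 (1 atm), 10% Pd/C, NaHCO3, EtOAc, rt; filter under Ar; then Ag2O, MgSO4, rt, 30 min, dark; filter, use crude
Reagents that add atoms: none
Why: Buffered hydrogenolysis of the two benzyl ethers should leave acetal, isopropyl ether and ketone intact, and Ag2O dehydrogenation of the para-hydroquinone is the standard mild route to acylbenzoquinones and is too weak to oxidise ring B; the acid-sensitive hydroquinone acetal is never purified.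

Step 7
Reactants: 12 rac-2-[3,3-dimethoxy-2-(2,4,5-trimethoxyphenyl)propanoyl]-5-isopropoxy-1,4-benzoquinone
Product: 15 5,8-dihydroxy-7-isopropoxy-3-(2,4,5-trimethoxyphenyl)chromen-4-one, via quinonyl enol 13 (not isolated), via 8aH-chromenedione adduct 14 (not isolated)
Conditions: 0.5 M aq. H2SO4–MeCN (1:4), 0.002 M in 12, degassed, Ar, 25–40 °C, dark; then aq. Na2S2O4 wash
Reagents that add atoms: water, O
Why: Proposed new method: aqueous acid hydrolyses the acetal to the formyl ketone, which rests as chelated Z-enol 13; after rotation about the C3–C4 bond its oxygen adds to quinone carbon C8a, the β-position of both the C5 quinone carbonyl and the C4 ketone, and adduct 14 shifts its 8a-hydrogen to O8 so that ring A aromatises as the 5,8-diol. The nearest known reaction type is the intramolecular oxa-Michael addition of a phenol oxygen to an acylquinone, by which 2-hydroxyaryl 2,5-dihydroxyphenyl ketones are converted into xanthones after oxidation; here an enol oxygen takes the place of the phenol. Ring C closes in the 6-endo-trig mode, the C4a=C8a bond lying inside the new ring. No stereocentre is created, and the racemic α-centre of 12 becomes sp2 C3. The step needs oxygen rather than C6' of ring B to attack C8a, and C8a rather than C6 to be attacked: the enol is the more acidic and nearer nucleophile, whereas C6' has only one ortho methoxy group and no strong acid to drive a Friedel–Crafts closure, and C6 is the donor-deactivated α-carbon of the vinylogous ester O7–C7=C6–C5=O that the tether cannot reach. Because the quinone has no hydroxyl, closure through O5 is excluded, a non-nucleophilic acid avoids hydrochlorination of the quinone, and high dilution without air holds back electron exchange between product hydroquinone and unreacted quinone.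

Step 8
Reactants: 15 5,8-dihydroxy-7-isopropoxy-3-(2,4,5-trimethoxyphenyl)chromen-4-one
Product: 16 5-hydroxy-7-isopropoxy-8-methoxy-3-(2,4,5-trimethoxyphenyl)chromen-4-one
Conditions: MeI (1.1 equiv), K2CO3, acetone, 40 °C, Ar
Reagents that add atoms: iodomethane, CI
Why: Williamson methylation with one equivalent of MeI should go to O8, because the 5-OH is locked in a peri hydrogen bond to the C4 carbonyl and resists carbonate-mediated alkylation, the usual selectivity of 5-hydroxyflavonoids.

Step 9
Reactants: 16 5-hydroxy-7-isopropoxy-8-methoxy-3-(2,4,5-trimethoxyphenyl)chromen-4-one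
Product: 17 5,7-dihydroxy-8-methoxy-3-(2,4,5-trimethoxyphenyl)chromen-4-one (isocaviunin)
Conditions: BCl3 (3 equiv), CH2Cl2, −78 → 0 °C; then aq. NaHCO3
Reagents that add atoms: none
Why: Lewis acid dealkylation with BCl3 removes a secondary isopropyl group from an aryl ether far faster than a methyl group, so the four methoxy groups should survive at low temperature.

Step 10
Reactants: 17 5,7-dihydroxy-8-methoxy-3-(2,4,5-trimethoxyphenyl)chromen-4-one; 18 3-chloro-3-methylbut-1-yne
Product: 19 5-hydroxy-8-methoxy-7-[(2-methylbut-3-yn-2-yl)oxy]-3-(2,4,5-trimethoxyphenyl)chromen-4-one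
Conditions: 18 (3 equiv), K2CO3, KI, CuI (cat.), acetone, reflux
Reagents that add atoms: none
Why: Copper-assisted O-alkylation by the tertiary propargylic chloride should take place at the acidic, unchelated 7-OH and leave the chelated 5-OH free.

Step 11
Reactants: 19 5-hydroxy-8-methoxy-7-[(2-methylbut-3-yn-2-yl)oxy]-3-(2,4,5-trimethoxyphenyl)chromen-4-one
Product: 20 5-hydroxy-8-methoxy-7-[(2-methylbut-3-en-2-yl)oxy]-3-(2,4,5-trimethoxyphenyl)chromen-4-one
Conditions: H2 (1 atm), Pd/CaCO3 poisoned with Pb(OAc)2, quinoline, EtOAc, rt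
Reagents that add atoms: none
Why: Semihydrogenation on lead-poisoned Pd/CaCO3 should stop at the terminal alkene and leave the C2=C3 bond of the chromone untouched.

Step 12
Reactants: 20 5-hydroxy-8-methoxy-7-[(2-methylbut-3-en-2-yl)oxy]-3-(2,4,5-trimethoxyphenyl)chromen-4-one
Product: 22 6-prenylisocaviunin, 5,7-dihydroxy-8-methoxy-6-(3-methylbut-2-en-1-yl)-3-(2,4,5-trimethoxyphenyl)chromen-4-one, via ortho-dienone 21 (not isolated)
Conditions: PhNEt2, 130–140 °C, Ar
Reagents that add atoms: none
Why: Aromatic Claisen [3,3] rearrangement of the 1,1-dimethylallyl ether should deliver the allyl terminus as a prenyl group to C6, the only free ortho position since C8 carries the methoxy group, after which dienone 21 enolises to the 7-phenol.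

**Compound list**

1 | resorcinol | Oc1cccc(O)c1 | starting material
2 | 2,4,5-trimethoxyphenylacetic acid | COc1cc(OC)c(CC(=O)O)cc1OC | starting material
3 | 1-(2,4-dihydroxyphenyl)-2-(2,4,5-trimethoxyphenyl)ethan-1-one | COc1cc(OC)c(CC(=O)c2ccc(O)cc2O)cc1OC | intermediate
4 | 1-(2-hydroxy-4-isopropoxyphenyl)-2-(2,4,5-trimethoxyphenyl)ethan-1-one | COc1cc(OC)c(CC(=O)c2ccc(OC(C)C)cc2O)cc1OC | intermediate
5 | potassium 4-hydroxy-2-isopropoxy-5-[(2,4,5-trimethoxyphenyl)acetyl]phenyl sulfate | COc1cc(OC)c(CC(=O)c2cc(OS(=O)(=O)[O-])c(OC(C)C)cc2O)cc1OC.[K+] | intermediate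
6 | 1-(2,5-dihydroxy-4-isopropoxyphenyl)-2-(2,4,5-trimethoxyphenyl)ethan-1-one | COc1cc(OC)c(CC(=O)c2cc(O)c(OC(C)C)cc2O)cc1OC | intermediate
7 | 1-[2,5-bis(benzyloxy)-4-isopropoxyphenyl]-2-(2,4,5-trimethoxyphenyl)ethan-1-one | COc1cc(OC)c(CC(=O)c2cc(OCc3ccccc3)c(OC(C)C)cc2OCc4ccccc4)cc1OC | intermediate
8 | trimethyl orthoformate | COC(OC)OC | starting material
9 | (Z)-{1-[2,5-bis(benzyloxy)-4-isopropoxyphenyl]-2-(2,4,5-trimethoxyphenyl)ethenyl}oxy(trimethyl)silane (Z expected) | COc1cc(OC)c(/C=C(\O[Si](C)(C)C)c2cc(OCc3ccccc3)c(OC(C)C)cc2OCc4ccccc4)cc1OC | intermediate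
10 | rac-1-[2,5-bis(benzyloxy)-4-isopropoxyphenyl]-3,3-dimethoxy-2-(2,4,5-trimethoxyphenyl)propan-1-one | COc1cc(OC)c(C(C(OC)OC)C(=O)c2cc(OCc3ccccc3)c(OC(C)C)cc2OCc4ccccc4)cc1OC | intermediate
11 | rac-1-(2,5-dihydroxy-4-isopropoxyphenyl)-3,3-dimethoxy-2-(2,4,5-trimethoxyphenyl)propan-1-one | COc1cc(OC)c(C(C(OC)OC)C(=O)c2cc(O)c(OC(C)C)cc2O)cc1OC | intermediate
12 | rac-2-[3,3-dimethoxy-2-(2,4,5-trimethoxyphenyl)propanoyl]-5-isopropoxy-1,4-benzoquinone | O=C1C(C(=O)C(C(OC)OC)c2cc(OC)c(OC)cc2OC)=CC(=O)C(OC(C)C)=C1 | intermediate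
13 | 2-[(Z)-3-hydroxy-2-(2,4,5-trimethoxyphenyl)prop-2-enoyl]-5-isopropoxy-1,4-benzoquinone | O=C1C(C(=O)/C(=C\O)c2cc(OC)c(OC)cc2OC)=CC(=O)C(OC(C)C)=C1 | intermediate
14 | rac-5-hydroxy-7-isopropoxy-3-(2,4,5-trimethoxyphenyl)-8aH-chromene-4,8-dione | COc1cc(OC)c(C2=COC3C(=O)C(OC(C)C)=CC(O)=C3C2=O)cc1OC | intermediate
15 | 5,8-dihydroxy-7-isopropoxy-3-(2,4,5-trimethoxyphenyl)chromen-4-one | COc1cc(OC)c(-c2coc3c(O)c(OC(C)C)cc(O)c3c2=O)cc1OC | intermediate
16 | 5-hydroxy-7-isopropoxy-8-methoxy-3-(2,4,5-trimethoxyphenyl)chromen-4-one | COc1cc(OC)c(-c2coc3c(OC)c(OC(C)C)cc(O)c3c2=O)cc1OC | intermediate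
17 | 5,7-dihydroxy-8-methoxy-3-(2,4,5-trimethoxyphenyl)chromen-4-one (isocaviunin) | COc1cc(OC)c(-c2coc3c(OC)c(O)cc(O)c3c2=O)cc1OC | intermediate
18 | 3-chloro-3-methylbut-1-yne | C#CC(C)(C)Cl | starting material
19 | 5-hydroxy-8-methoxy-7-[(2-methylbut-3-yn-2-yl)oxy]-3-(2,4,5-trimethoxyphenyl)chromen-4-one | COc1cc(OC)c(-c2coc3c(OC)c(OC(C)(C)C#C)cc(O)c3c2=O)cc1OC | intermediate
20 | 5-hydroxy-8-methoxy-7-[(2-methylbut-3-en-2-yl)oxy]-3-(2,4,5-trimethoxyphenyl)chromen-4-one | COc1cc(OC)c(-c2coc3c(OC)c(OC(C)(C)C=C)cc(O)c3c2=O)cc1OC | intermediate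
21 | rac-5-hydroxy-8-methoxy-6-(3-methylbut-2-en-1-yl)-3-(2,4,5-trimethoxyphenyl)-6H-chromene-4,7-dione | COc1cc(OC)c(C2=COC3=C(OC)C(=O)C(CC=C(C)C)C(O)=C3C2=O)cc1OC | intermediate
22 | 6-prenylisocaviunin, 5,7-dihydroxy-8-methoxy-6-(3-methylbut-2-en-1-yl)-3-(2,4,5-trimethoxyphenyl)chromen-4-one | COc1cc(OC)c(-c2coc3c(OC)c(O)c(CC=C(C)C)c(O)c3c2=O)cc1OC | target

**Totals**

Total step count: 12. Longest linear sequence: 12 steps (from 1 and 2 to 22; 8 and 18 enter as single compounds).

**Steps most likely to fail**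

Step 7 (Proposed new method). Three processes could divert the closure:
- carbon attack by C6' of ring B on C8a, a Friedel–Crafts-type closure to a six-membered carbocycle;
- electron transfer from product hydroquinone to unreacted quinone, which would return reduced precursor that then cyclises through its free ortho phenol onto the unmasked formyl carbon, the wrong way round;
- acid-promoted enolisation at the α-carbon of 12 followed by internal redox isomerisation of the side chain.

The fallback uses only established isoflavone chemistry, sets out from 2 and returns at 15. Compound 2 would be condensed with commercial phloroglucinol (Oc1cc(O)cc(O)c1) in BF3·OEt2 at 85 °C to give 1-(2,4,6-trihydroxyphenyl)-2-(2,4,5-trimethoxyphenyl)ethan-1-one F1. Ring closure with DMF, BF3·OEt2 and MeSO2Cl should give 5,7-dihydroxy-3-(2,4,5-trimethoxyphenyl)chromen-4-one F2. 2-Bromopropane and K2CO3 would alkylate the unchelated O7 to give 5-hydroxy-7-isopropoxy-3-(2,4,5-trimethoxyphenyl)chromen-4-one F3. Elbs oxidation with K2S2O8 in aqueous KOH and pyridine, para to the chelated 5-OH, should give potassium 5-hydroxy-7-isopropoxy-4-oxo-3-(2,4,5-trimethoxyphenyl)chromen-8-yl sulfate F4, and hot aqueous HCl would hydrolyse it to 15.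

Step 3. Persulfate hydroxylation commonly stalls at partial conversion, and sulfate radicals may also oxidise the benzylic methylene or ring B, so material could be lost to over-oxidation and polymeric by-products. The fallback builds the oxygenation into ring A before acylation; it sets out from 2 and returns at 7. Commercial 2,5-dihydroxybenzaldehyde (O=Cc1cc(O)ccc1O) would be benzylated (BnBr, K2CO3) to 2,5-bis(benzyloxy)benzaldehyde F5. Baeyer–Villiger oxidation with mCPBA and cleavage of the aryl formate with KOH in MeOH should give 2,5-bis(benzyloxy)phenol F6. 2-Bromopropane and K2CO3 would then give 1,4-bis(benzyloxy)-2-isopropoxybenzene F7. Acid 2 would be activated with (CF3CO)2O as 2,4,5-trimethoxyphenylacetic trifluoroacetic anhydride F8, which with catalytic H3PO4 should acylate F7 at the position para to the isopropoxy group and ortho to a benzyloxy group, giving 7.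

Step 5. Under Me3SiOSO2CF3 the β-keto acetal may lose methanol to the conjugated methyl enol ether, and the dimethoxycarbenium ion may be captured by free positions of the electron-rich arenes instead of the enol silane. The fallback separates C–C bond formation from acetalisation; it sets out from 7 and returns at 10. Crossed Claisen formylation of 7 with ethyl formate and NaH in THF should give (Z)-1-[2,5-bis(benzyloxy)-4-isopropoxyphenyl]-3-hydroxy-2-(2,4,5-trimethoxyphenyl)prop-2-en-1-one F9, and treatment with 8 in MeOH with catalytic p-TsOH at room temperature would convert it into 10.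

**Further compounds**

F1 | step 7 | 1-(2,4,6-trihydroxyphenyl)-2-(2,4,5-trimethoxyphenyl)ethan-1-one | COc1cc(OC)c(CC(=O)c2c(O)cc(O)cc2O)cc1OC
F2 | step 7 | 5,7-dihydroxy-3-(2,4,5-trimethoxyphenyl)chromen-4-one | COc1cc(OC)c(-c2coc3cc(O)cc(O)c3c2=O)cc1OC
F3 | step 7 | 5-hydroxy-7-isopropoxy-3-(2,4,5-trimethoxyphenyl)chromen-4-one | COc1cc(OC)c(-c2coc3cc(OC(C)C)cc(O)c3c2=O)cc1OC
F4 | step 7 | potassium 5-hydroxy-7-isopropoxy-4-oxo-3-(2,4,5-trimethoxyphenyl)chromen-8-yl sulfate | COc1cc(OC)c(-c2coc3c(OS(=O)(=O)[O-])c(OC(C)C)cc(O)c3c2=O)cc1OC.[K+]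
F5 | step 3 | 2,5-bis(benzyloxy)benzaldehyde | O=Cc1cc(OCc2ccccc2)ccc1OCc3ccccc3
F6 | step 3 | 2,5-bis(benzyloxy)phenol | Oc1cc(OCc2ccccc2)ccc1OCc3ccccc3
F7 | step 3 | 1,4-bis(benzyloxy)-2-isopropoxybenzene | CC(C)Oc1cc(OCc2ccccc2)ccc1OCc3ccccc3
F8 | step 3 | 2,4,5-trimethoxyphenylacetic trifluoroacetic anhydride | COc1cc(OC)c(CC(=O)OC(=O)C(F)(F)F)cc1OC
F9 | step 5 | (Z)-1-[2,5-bis(benzyloxy)-4-isopropoxyphenyl]-3-hydroxy-2-(2,4,5-trimethoxyphenyl)prop-2-en-1-one | O/C=C(\C(=O)c2cc(OCc3ccccc3)c(OC(C)C)cc2OCc4ccccc4)c1cc(OC)c(OC)cc1OC
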